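**Plan**
- Retrosynthesis: the arene is taken back by two hydrogens and one O–Si bond to a silylated cyclohexenone β-keto ester. That ring is cut at C4=C5 (alkene metathesis), C1–C6 (enolate allylation) and C1–C2 (acylation of a malonate half-ester). The alkyl O–C(=O) bond goes back to Meldrum's acid plus the alcohol, and the chain is cut between C16 and C17.
- Forward: the chain is joined by copper-catalysed alkyl–alkyl coupling and reduced to the alcohol, which opens Meldrum's acid. Silylated vinylglycolic acid is attached (C1–C2) and allyl bromide adds C5–C6. The only ring then closes by metathesis, DDQ aromatises it and fluoride frees the catechol.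
- Enabling feature: in the benzene ring C1, C2 and C3 carry the ester and the two oxygens, while C4, C5 and C6 carry only hydrogen. The C4–C5 edge can therefore be made as an alkene from a vinyl carbinol (C3–C4) and an allyl group (C5–C6) on a β-keto ester (C1, C2), and the ring so formed is two hydrogens short of the arene.
- Stereochemistry: the target has no stereocentre. C1 and C3 of the intermediates arise as uncontrolled mixtures and both become sp2 on aromatisation.

Key step: step 8

Remark: ring atoms are numbered C1 (ester-bearing), C2 and C3 (oxygen-bearing) and C4–C6 (CH), and the same numbers are used for the acyclic and cyclohexenone precursors. Methyl 2-hydroxybut-3-enoate is assumed to be the racemate, which is harmless because its stereocentre disappears.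

**Route**

Step 1
Reactants: 1 1-bromo-4-methylpentane; 2 16-bromohexadecanoic acid
Product: 4 20-methylhenicosanoic acid, via 4-methylpentylmagnesium bromide 3 (not isolated)
Conditions: 1 (2.6 equiv), Mg, THF, 40 °C; then 2, Li2CuCl4 (3 mol%), THF, −20 °C → rt; aq. HCl
Reagents that add atoms: none
Why: Li2CuCl4-catalysed alkyl–alkyl cross-coupling of a primary Grignard reagent with a primary bromide (Kochi-type coupling) should run cleanly because the first equivalent of 3 converts the acid into an inert magnesium carboxylate, and the acidic product is freed from hydrocarbon by-products by base extraction.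

Step 2
Reactants: 4 20-methylhenicosanoic acid
Product: 5 20-methylhenicosan-1-ol
Conditions: LiAlH4, THF, 0 °C → 65 °C; H2O, aq. NaOH
Reagents that add atoms: none
Why: Hydride reduction of a carboxylic acid to the primary alcohol with LiAlH4 is standard, and the saturated chain offers no competing site.

Step 3
Reactants: 5 20-methylhenicosan-1-ol; 6 Meldrum's acid (2,2-dimethyl-1,3-dioxane-4,6-dione)
Product: 7 3-[(20-methylhenicosyl)oxy]-3-oxopropanoic acid (mono-20-methylhenicosyl malonate)
Conditions: toluene, 110 °C
Reagents that add atoms: none
Why: Thermal alcoholysis of Meldrum's acid (acyl substitution with ring opening and loss of acetone) gives the malonic half-ester directly, without diester formation or a coupling reagent.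

Step 4
Reactants: 8 methyl 2-hydroxybut-3-enoate (racemic)
Product: 9 methyl 2-(tert-butyldimethylsilyloxy)but-3-enoate (racemic)
Conditions: TBSCl, imidazole, DMF, rt
Reagents that add atoms: tert-butyldimethylsilyl chloride (TBSCl), CC(C)(C)[Si](C)(C)Cl
Why: Silylation of a secondary alcohol with TBSCl and imidazole is routine, and the bulky silyl ether shields the C3 oxygen and should survive the later enolate, metathesis and quinone steps.

Step 5
Reactants: 9 methyl 2-(tert-butyldimethylsilyloxy)but-3-enoate
Product: 10 2-(tert-butyldimethylsilyloxy)but-3-enoic acid (racemic)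
Conditions: LiOH·H2O, THF/H2O, 0 °C; then aq. HCl (1 mol/L) to pH 3–4, 0 °C
Reagents that add atoms: LiOH, [Li+].[OH-]
Why: Saponification of the methyl ester with LiOH at 0 °C should leave the secondary silyl ether intact, and the short, cold exposure to hydroxide is expected to keep the β,γ-alkene out of conjugation.

Step 6
Reactants: 10 2-(tert-butyldimethylsilyloxy)but-3-enoic acid; 7 3-[(20-methylhenicosyl)oxy]-3-oxopropanoic acid
Product: 13 20-methylhenicosyl 4-(tert-butyldimethylsilyloxy)-3-oxohex-5-enoate, via acyl imidazolide 11 (not isolated), via acylmalonic acid half-ester 12 (not isolated)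
Conditions: 10, 1,1'-carbonyldiimidazole, THF, rt; separately 7, MgCl2, Et3N, THF, rt; combine, rt → 40 °C; aq. citric acid
Reagents that add atoms: none
Why: Masamune–Brooks β-keto ester synthesis, in which the magnesium enolate of the malonate half-ester is C-acylated by the neutral acyl imidazolide and the adduct loses CO2, forms the C1–C2 bond under conditions mild enough that the α-silyloxy β,γ-unsaturated acyl unit should not enolise.

Step 7
Reactants: 13 20-methylhenicosyl 4-(tert-butyldimethylsilyloxy)-3-oxohex-5-enoate
Product: 14 20-methylhenicosyl 2-allyl-4-(tert-butyldimethylsilyloxy)-3-oxohex-5-enoate (mixture of diastereomers)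
Conditions: NaH (0.95 equiv), THF/DMF, 0 °C; allyl bromide (1.0 equiv), 0 °C → rt
Reagents that add atoms: allyl bromide, C=CCBr
Why: C-Alkylation of a β-keto ester sodium enolate with the soft electrophile allyl bromide forms the C1–C6 bond; a slight deficit of base limits double allylation and leaves the less acidic C3–H untouched, and the new centre at C1 needs no control because it is erased later.

Step 8
Reactants: 14 20-methylhenicosyl 2-allyl-4-(tert-butyldimethylsilyloxy)-3-oxohex-5-enoate
Product: 15 20-methylhenicosyl 3-(tert-butyldimethylsilyloxy)-2-oxocyclohex-4-ene-1-carboxylate (mixture of diastereomers, partly present as the C1=C2 enol)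
Conditions: second-generation Grubbs catalyst (H2IMes)(PCy3)Cl2Ru=CHPh (5 mol%), 1,4-benzoquinone (10 mol%), CH2Cl2 (0.005 mol/L), 40 °C
Reagents that add atoms: none
Why: Olefin metathesis: the ruthenium benzylidene exchanges onto the unhindered allyl terminus (C5), the new alkylidene adds across the vinyl group (C4) in a [2+2] cycloaddition, and the metallacyclobutane cycloreverts to give the C4=C5 bond with ethylene as the volatile co-product. The closest known reaction type is ring-closing metathesis of 1,7-dienes to cyclohexenes, including dienyl ketones that give cyclohexenones which are afterwards aromatised to phenols. The single ring, the six-membered carbocycle that becomes the arene, closes by this intramolecular alkene–alkene metathesis between C4 and C5, a ring size for which closure is fast. No stereocentre is created; C1 and C3 stay as the mixtures carried in from steps 7 and 4 and both are erased in step 9. The step needs ring closure to win over acyclic diene oligomerisation and over migration of the allyl double bond: high dilution and escape of ethylene should secure the former, 1,4-benzoquinone as a scavenger of ruthenium hydrides the latter, and the bulky silyl ether steers catalyst loading to the allyl arm and keeps the C3 oxygen from binding ruthenium.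

Step 9
Reactants: 15 20-methylhenicosyl 3-(tert-butyldimethylsilyloxy)-2-oxocyclohex-4-ene-1-carboxylate
Product: 16 20-methylhenicosyl 3-(tert-butyldimethylsilyloxy)-2-hydroxybenzoate
Conditions: DDQ (1.1 equiv), toluene, rt
Reagents that add atoms: none
Why: Quinone dehydrogenation: the C1=C2 enol of 15 is a cyclohexa-1,4-diene, so hydride transfer from the doubly allylic C6 (or C3) to DDQ gives an arenium ion that loses a proton to the arene, the known aromatisation of cyclohexadienes and cyclic β-keto esters by DDQ, while the silyl ether holds the C3 oxygen in place.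

Step 10
Reactants: 16 20-methylhenicosyl 3-(tert-butyldimethylsilyloxy)-2-hydroxybenzoate
Product: 17 Gentiside A (20-methylhenicosyl 2,3-dihydroxybenzoate)
Conditions: Bu4NF, AcOH, THF, 0 °C, under argon
Reagents that add atoms: none
Why: Fluoride-mediated cleavage of an aryl silyl ether is fast at 0 °C, and buffering with AcOH should prevent catecholate formation, air oxidation and attack on the ester.

**Compound list**
1 | 1-bromo-4-methylpentane | CC(C)CCCBr | starting material
2 | 16-bromohexadecanoic acid | OC(=O)CCCCCCCCCCCCCCCBr | starting material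
3 | 4-methylpentylmagnesium bromide | CC(C)CCC[Mg]Br | intermediate
4 | 20-methylhenicosanoic acid | CC(C)CCCCCCCCCCCCCCCCCCC(=O)O | intermediate
5 | 20-methylhenicosan-1-ol | CC(C)CCCCCCCCCCCCCCCCCCCO | intermediate
6 | Meldrum's acid (2,2-dimethyl-1,3-dioxane-4,6-dione) | CC1(C)OC(=O)CC(=O)O1 | starting material
7 | 3-[(20-methylhenicosyl)oxy]-3-oxopropanoic acid | CC(C)CCCCCCCCCCCCCCCCCCCOC(=O)CC(=O)O | intermediate
8 | methyl 2-hydroxybut-3-enoate (racemic) | C=CC(O)C(=O)OC | starting material
9 | methyl 2-(tert-butyldimethylsilyloxy)but-3-enoate (racemic) | C=CC(O[Si](C)(C)C(C)(C)C)C(=O)OC | intermediate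
10 | 2-(tert-butyldimethylsilyloxy)but-3-enoic acid (racemic) | C=CC(O[Si](C)(C)C(C)(C)C)C(=O)O | intermediate
11 | 1-[2-(tert-butyldimethylsilyloxy)but-3-enoyl]imidazole (racemic) | C=CC(O[Si](C)(C)C(C)(C)C)C(=O)n1ccnc1 | intermediate
12 | 4-(tert-butyldimethylsilyloxy)-2-[(20-methylhenicosyloxy)carbonyl]-3-oxohex-5-enoic acid (mixture of diastereomers) | CC(C)CCCCCCCCCCCCCCCCCCCOC(=O)C(C(=O)O)C(=O)C(O[Si](C)(C)C(C)(C)C)C=C | intermediate
13 | 20-methylhenicosyl 4-(tert-butyldimethylsilyloxy)-3-oxohex-5-enoate (racemic) | CC(C)CCCCCCCCCCCCCCCCCCCOC(=O)CC(=O)C(O[Si](C)(C)C(C)(C)C)C=C | intermediate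
14 | 20-methylhenicosyl 2-allyl-4-(tert-butyldimethylsilyloxy)-3-oxohex-5-enoate (mixture of diastereomers) | CC(C)CCCCCCCCCCCCCCCCCCCOC(=O)C(CC=C)C(=O)C(O[Si](C)(C)C(C)(C)C)C=C | intermediate
15 | 20-methylhenicosyl 3-(tert-butyldimethylsilyloxy)-2-oxocyclohex-4-ene-1-carboxylate (mixture of diastereomers) | CC(C)CCCCCCCCCCCCCCCCCCCOC(=O)C1CC=CC(O[Si](C)(C)C(C)(C)C)C1=O | intermediate
16 | 20-methylhenicosyl 3-(tert-butyldimethylsilyloxy)-2-hydroxybenzoate | CC(C)CCCCCCCCCCCCCCCCCCCOC(=O)c1cccc(O[Si](C)(C)C(C)(C)C)c1O | intermediate
17 | Gentiside A (20-methylhenicosyl 2,3-dihydroxybenzoate) | CC(C)CCCCCCCCCCCCCCCCCCCOC(=O)c1cccc(O)c1O | target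

**Step count and risks**

Total steps: 10. Longest linear sequence: 8 steps (steps 1, 2, 3, 6, 7, 8, 9, 10); steps 4 and 5 form the short side branch that joins at step 6.

Steps most likely to fail:

Step 8. The chelating enol of the β-keto ester may tie up the ruthenium carbene, intermolecular metathesis may outrun ring closure, or a ruthenium hydride may shift the allyl double bond before closure. The fallback sets out from 14 and masks the β-keto ester. Silylation with Me3SiCl and Et3N in CH2Cl2 should give the enol ether in which the chelate geometry holds both alkenyl arms on the same side, 20-methylhenicosyl (2Z)-2-allyl-4-(tert-butyldimethylsilyloxy)-3-(trimethylsilyloxy)hexa-2,5-dienoate F1. This non-chelating, pre-organised triene is closed with the same second-generation Grubbs catalyst to 20-methylhenicosyl 3-(tert-butyldimethylsilyloxy)-2-(trimethylsilyloxy)cyclohexa-1,4-diene-1-carboxylate F2. DDQ in toluene then aromatises the 1,4-diene to 20-methylhenicosyl 3-(tert-butyldimethylsilyloxy)-2-(trimethylsilyloxy)benzoate F3, whose labile aryl trimethylsilyl ether is hydrolysed during aqueous work-up. The route is rejoined at 16.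

Step 9. The hydroquinone formed is acidic and may promote loss of silanol from the enol, giving a ring without the C3 oxygen, or the enol may add to the quinone instead of transferring hydride. The fallback sets out from 15 and dehydrogenates by a non-acidic two-electron path. Selenenylation at C1 with PhSeCl and pyridine in CH2Cl2 at 0 °C should give 20-methylhenicosyl 3-(tert-butyldimethylsilyloxy)-2-oxo-1-(phenylselanyl)cyclohex-4-ene-1-carboxylate F4. Oxidation with aqueous H2O2 at 0 °C gives 20-methylhenicosyl 3-(tert-butyldimethylsilyloxy)-2-oxo-1-(phenylseleninyl)cyclohex-4-ene-1-carboxylate F5. Its syn-elimination, possible only toward C6, gives 20-methylhenicosyl 5-(tert-butyldimethylsilyloxy)-6-oxocyclohexa-1,3-diene-1-carboxylate F6, which tautomerises to the phenol. The route is rejoined at 16.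

Step 7. A second alkylation of the product enolate, O-allylation, or base-induced migration of the vinyl double bond into conjugation with the ketone may erode the mono-C-allyl compound. The fallback brings C5–C6 in with the ester instead of alkylating. It sets out from 5, which is acylated with pent-4-enoyl chloride (Et3N, DMAP, CH2Cl2) to 20-methylhenicosyl pent-4-enoate F7. The lithium enolate of this ester (LiN(iPr)2, THF, −78 °C, two equivalents, surplus ester recovered) is C-acylated in a crossed Claisen condensation by imidazolide 11, prepared from 10 and 1,1'-carbonyldiimidazole as in step 6. This forms C1–C2 with the allyl group already in place, and the route is rejoined at 14.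

**Further compounds**
F1 | step 8 | 20-methylhenicosyl (2Z)-2-allyl-4-(tert-butyldimethylsilyloxy)-3-(trimethylsilyloxy)hexa-2,5-dienoate | CC(C)CCCCCCCCCCCCCCCCCCCOC(=O)/C(CC=C)=C(\O[Si](C)(C)C)C(O[Si](C)(C)C(C)(C)C)C=C
F2 | step 8 | 20-methylhenicosyl 3-(tert-butyldimethylsilyloxy)-2-(trimethylsilyloxy)cyclohexa-1,4-diene-1-carboxylate | CC(C)CCCCCCCCCCCCCCCCCCCOC(=O)C1=C(O[Si](C)(C)C)C(O[Si](C)(C)C(C)(C)C)C=CC1
F3 | step 8 | 20-methylhenicosyl 3-(tert-butyldimethylsilyloxy)-2-(trimethylsilyloxy)benzoate | CC(C)CCCCCCCCCCCCCCCCCCCOC(=O)c1cccc(O[Si](C)(C)C(C)(C)C)c1O[Si](C)(C)C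
F4 | step 9 | 20-methylhenicosyl 3-(tert-butyldimethylsilyloxy)-2-oxo-1-(phenylselanyl)cyclohex-4-ene-1-carboxylate | CC(C)CCCCCCCCCCCCCCCCCCCOC(=O)C1([Se]c2ccccc2)CC=CC(O[Si](C)(C)C(C)(C)C)C1=O
F5 | step 9 | 20-methylhenicosyl 3-(tert-butyldimethylsilyloxy)-2-oxo-1-(phenylseleninyl)cyclohex-4-ene-1-carboxylate | CC(C)CCCCCCCCCCCCCCCCCCCOC(=O)C1([Se](=O)c2ccccc2)CC=CC(O[Si](C)(C)C(C)(C)C)C1=O
F6 | step 9 | 20-methylhenicosyl 5-(tert-butyldimethylsilyloxy)-6-oxocyclohexa-1,3-diene-1-carboxylate | CC(C)CCCCCCCCCCCCCCCCCCCOC(=O)C1=CC=CC(O[Si](C)(C)C(C)(C)C)C1=O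
F7 | step 7 | 20-methylhenicosyl pent-4-enoate | CC(C)CCCCCCCCCCCCCCCCCCCOC(=O)CCC=C
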